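# Design of a total synthesis of CNP0243830.4 (38) by a late chromium benzannulation

Numbering used throughout. Left octalin: ring A = C5–C10 (C5=C6, C8–CH3, C9 with CH3 and the arylmethyl group, C10–H); ring B = C1–C5/C10 (C4 with CH3 and tether carbon C11). Right octalin: ring C = C1'–C5'/C10' (C1'=C10', C4' gem-dimethyl, C5'–H); ring D = C5'–C10' (C8'–CH3, C9' with CH3 and tether carbon C12).

## The problem

Compound 38 is two halimane-type octalins joined by a C11–C12 tether whose two ends are both quaternary ring carbons, so every bond made to or inside the tether is neopentylic. Its seven stereocentres fall into two sets (C4, C8, C9, C10 and C5', C8', C9') that the tether insulates from each other, so each half needs its own source of absolute configuration. Inside each half, C8/C9 can direct C10, and an allylic carbinol next to the sp2 ring-fusion carbon can direct the neighbouring quaternary carbon. The two tether-bearing carbons have opposite relations to the adjacent ring-fusion hydrogen (C11 trans to H10, C12 cis to H5'), so one uniform reaction cannot serve both. The aryl hydrogen sulfates are acid-labile and the free hydroquinone is air-sensitive, so both must come last. Each trisubstituted alkene sits next to a quaternary carbon and can slip into the tetrasubstituted ring-fusion position under protic acid or metal hydrides. The arene is a 2-alkyl-1,4-dioxygenated benzene held on C9 through a single CH2. That is the pattern a terminal alkyne, a vinyl(methoxy)carbene ligand and one CO give on benzannulation, so the arene can be built last on a propargyl group at C9.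

## Retrosynthesis

**38 ⇐ 37 ⇐ 36 ⇐ 35.** The two S–O bonds are cut first, then the hydroquinone 37 is traced through quinone 36 to the hydroquinone monomethyl ether 35. Direct O-demethylation of 35 would need a Lewis acid or hot thiolate next to two migration-prone alkenes. Oxidative demethylation with tetravalent cerium runs at 0 °C, and dithionite returns the hydroquinone. The forward steps must sulfate both phenols completely under non-acidic conditions.

**35 ⇐ 31 + 34 (key disconnection).** Three ring C–C bonds of the arene are cut: alkyne CH to carbene carbon, internal alkyne carbon to CO, and CO to the vinyl terminus. The neighbouring option, attaching a preformed dimethoxybenzyl unit at C9, would carry an electron-rich arene through dissolving-metal, hexavalent chromium and organocopper steps. The precursor 31 is an arene-free hydrocarbon with one terminal alkyne; 34 comes from Cr(CO)6 (32). The forward reaction must insert the alkyne with the bulky substituent next to the CO-derived carbon and leave two trisubstituted alkenes alone.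

**31 ⇐ 29 ⇐ 28.** No skeletal bond is cut. The propargyl group is traced to a methyl ketone (enol phosphate elimination) and that to an allyl group (Tsuji–Wacker oxidation). Allyl is chosen as the latent alkyne because it survives Li/NH3, aqueous acid, hydrides and Grignard reagents. A silyl alkyne would not survive the dissolving-metal step, and an acetal would not survive the acid that unmasks the ring B ketone. The forward oxidation must pick the monosubstituted alkene over two hindered trisubstituted ones.

**28 ⇐ 13 + 26.** The C4–C11 bond is cut. Cutting the central C11–C12 bond would join two neopentyl carbons and leave a functional group to remove next to a vinyl-bearing quaternary centre. Cutting C4–C11 as an allylic substitution creates the C4 quaternary centre and the C5=C6 alkene together, with the configuration relayed from the C6 carbinol of 26. Both partners are single octalins of similar size. The forward reaction must go γ and anti.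

**13 ⇐ 12 ⇐ 11 ⇐ 10.** The C9'–C12 bond is cut by a [3,3] shift of the ketene acetal of allylic alcohol 10. This delivers both tether carbons at the ester oxidation level, forms the C1'=C10' alkene, and places C12 on the face of the C1' oxygen, cis to H5'. The same kind of axial allylic alcohol is thus used suprafacially on the right and antarafacially on the left, which accounts for the opposite relations at C9' and C4.

**10 ⇐ 9 ⇐ 7 ⇐ 4 + 3 (⇐ 2 ⇐ 1).** Ring D is cut at C9'=C10' (aldol condensation) and C5'–C6' (conjugate addition to enone 4). The alternative of a Robinson annulation on a 3,3-dimethylcyclohexanone would have to react at the α-carbon next to the gem-dimethyl group. The precursors are the commodity enone 4 and bromo ketal 3. The forward chemistry needs an enantioselective conjugate addition for C5' and thermodynamic control at C8'.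

**26 ⇐ 25 ⇐ 24 ⇐ 22 ⇐ 21 ⇐ 20 ⇐ 17 + 18; 17 ⇐ 16 ⇐ 14.** Ring B is cut at C4=C5 (aldol condensation) and C10–C1. A direct cuprate addition of the C1 chain to a 4,4,5-trisubstituted cyclohexenone would enter anti to the axial C9 methyl and give the wrong C10. The chain is therefore put on first, by 1,2-addition of the Grignard reagent from 18 to enone 17 followed by oxidative transposition to 21, and hydrogen is delivered last (Li/NH3). The C8/C9 pair comes from asymmetric conjugate methylation of 14 with allylation of the enolate. The forward sequence needs the C10–H trans to the C9 methyl and an axial C6 alcohol.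

## Roads not taken

**Alternative 1:** The cut is the ring-fusion C5'–C4' bond of ring C, made by an Ireland–Claisen ring contraction of a cyclohexenyl δ-lactone through a boat transition state, giving acid A1. It forms ring C, the C5' stereocentre and the C1'=C10' alkene in one stereospecific event, and A1 already carries a protected two-carbon tether. Its weak points are that the ring D cyclohexene with C8' and the C9' quaternary centre must be made enantiopure beforehand, and that the C4' carboxyl has to be reduced to a methyl group at a neopentyl position, which costs about three steps. It is better than the chosen plan in one respect: C5' and the alkene position come from internal chirality transfer, with no external catalyst and no equilibration at C8'. The chosen plan sets against this a shorter path from enone 4, no carboxyl-to-methyl excision, and a quaternary centre made directly at the tether oxidation level (11).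

**Alternative 2:** The cut is ring A, made by a thermal endo Diels–Alder reaction between the ring B diene A2 and the arylmethylmaleic anhydride A3, giving the cis-fused anhydride A4. It sets C8, C9 and C10 and the C5=C6 alkene in one step with the arene attached, and the endo rule gives the correct C9/C10 relation; in step count for ring A it is clearly better than the eight steps to 26 here. Its weak points are facial selectivity across the diene, which rests on a methyl/ethynyl difference at C4; a trisubstituted dienophile meeting a hindered diene; and two anhydride carbonyls to reduce to methyl groups at neopentyl positions. The electron-rich arene would also have to survive every later step, including the union. The chosen plan sets against this relayed control of C4 from C6, no carbonyl-to-methyl reductions, and an arene that is absent until step 21.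

**Alternative 3:** The cut is the C10'–C9' bond of ring D, made by a 6-exo Heck cyclization of a ring C enol triflate onto a tethered trisubstituted alkene with Pd(OAc)2 and BINAP, giving the vinyl octalin A5. It is catalytic, forms the quaternary centre and ring D together, and is more atom-economical than the orthoester Claisen route to 11. Its weak points are that the catalyst and the existing C8' stereocentre may be mismatched, and that a palladium hydride is generated next to an alkene that can migrate to the ring fusion. The vinyl group of A5 also still needs hydroboration before it can be joined. The chosen plan sets against this a substrate-controlled suprafacial shift with no metal hydride, which delivers the tether as an ester ready for reduction.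

Key step: step 21

## Route

Remarks. The target is taken as the free bis(hydrogen sulfate) as drawn; it is liberated from the first-formed pyridinium salt by cation exchange. Compounds 2 and 3 are racemic; their methyl-bearing carbon becomes C8' and is equilibrated in step 4.

Step 1
Reactants: 1 3-acetyl-3-methyloxolan-2-one
Product: 2 5-bromo-3-methylpentan-2-one
Conditions: 48% aq HBr, 100 °C
Reagents that add atoms: hydrogen bromide, Br
Why: Bromide opens the lactone at the O–CH2 carbon and the β-keto acid loses CO2, the standard conversion of α-acyl butyrolactones into γ-halo ketones.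

Step 2
Reactants: 2 5-bromo-3-methylpentan-2-one
Product: 3 2-(4-bromobutan-2-yl)-2-methyl-1,3-dioxolane
Conditions: HOCH2CH2OH, TsOH (cat.), benzene, reflux, Dean–Stark
Reagents that add atoms: ethylene glycol, OCCO
Why: Acid-catalysed ketalization with azeotropic removal of water masks the ketone for the organometallic step.

Step 3
Reactants: 3 2-(4-bromobutan-2-yl)-2-methyl-1,3-dioxolane; 4 4,4-dimethylcyclohex-2-en-1-one
Product: 7 (3R)-4,4-dimethyl-3-[3-(2-methyl-1,3-dioxolan-2-yl)butyl]cyclohexan-1-one, via alkylmagnesium bromide 5 (not isolated), via dialkylzinc 6 (not isolated)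
Conditions: Mg, THF; Zn(OMe)2, Et2O, centrifuge; Cu(OTf)2 (2 mol %), (S,R,R)-BINOL bis(1-phenylethyl)amine phosphoramidite (4 mol %), 4, toluene, −30 °C; aq NH4Cl
Reagents that add atoms: none
Why: Copper-catalysed asymmetric conjugate addition of a salt-free dialkylzinc, a reaction type established for enone 4, sets C5'. The ligand enantiomer is the one that gives (S)-3-ethylcyclohexanone from cyclohexenone; the same facial sense is 3R here. The side-chain CH is formed as both epimers.

Step 4
Reactants: 7 (3R)-4,4-dimethyl-3-[3-(2-methyl-1,3-dioxolan-2-yl)butyl]cyclohexan-1-one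
Product: 9 (4aS,7S)-4,4,7,8-tetramethyl-3,4,4a,5,6,7-hexahydronaphthalen-1(2H)-one, via diketone 8 (not isolated)
Conditions: 2 M HCl, THF, 23 °C; then NaOMe, MeOH, 65 °C
Reagents that add atoms: none
Why: Ketal hydrolysis and intramolecular aldol condensation of C10' onto the side-chain ketone close ring D; the conjugated tetrasubstituted enone is the only dehydratable aldol. C8' equilibrates through the dienolate and should favour the epimer with the pseudoaxial methyl (no 1,2-allylic strain with the C9' methyl), trans to H5'; the minor epimer is separated and re-equilibrated.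

Step 5
Reactants: 9 (4aS,7S)-4,4,7,8-tetramethyl-3,4,4a,5,6,7-hexahydronaphthalen-1(2H)-one
Product: 10 (1S,4aS,7S)-4,4,7,8-tetramethyl-1,2,3,4,4a,5,6,7-octahydronaphthalen-1-ol
Conditions: LiBH(s-Bu)3, THF, −78 °C; then H2O
Reagents that add atoms: none
Why: 1,2-Reduction by a bulky hydride along the equatorial direction should give the axial C1' alcohol, cis to H5', which also avoids 1,3-allylic strain with the C9' methyl.

Step 6
Reactants: 10 (1S,4aS,7S)-4,4,7,8-tetramethyl-1,2,3,4,4a,5,6,7-octahydronaphthalen-1-ol
Product: 11 ethyl 2-[(1R,2S,4aS)-1,2,5,5-tetramethyl-1,2,3,4,4a,5,6,7-octahydronaphthalen-1-yl]acetate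
Conditions: MeC(OEt)3 (8 equiv), EtCO2H (10 mol %), xylene, 140 °C, EtOH distilled off
Reagents that add atoms: triethyl orthoacetate, CCOC(C)(OCC)OCC
Why: Johnson–Claisen rearrangement; the ketene acetal on the axial oxygen delivers CH2CO2Et suprafacially to C9' on the face of H5' and anti to the C8' methyl. This sets the quaternary centre and moves the alkene to C1'=C10'.

Step 7
Reactants: 11 ethyl 2-[(1R,2S,4aS)-1,2,5,5-tetramethyl-1,2,3,4,4a,5,6,7-octahydronaphthalen-1-yl]acetate
Product: 12 2-[(1R,2S,4aS)-1,2,5,5-tetramethyl-1,2,3,4,4a,5,6,7-octahydronaphthalen-1-yl]ethan-1-ol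
Conditions: LiAlH4, Et2O, 0 °C; aq NaOH work-up
Reagents that add atoms: none
Why: Standard hydride reduction of an ester to the primary alcohol; the isolated alkene is inert.

Step 8
Reactants: 12 2-[(1R,2S,4aS)-1,2,5,5-tetramethyl-1,2,3,4,4a,5,6,7-octahydronaphthalen-1-yl]ethan-1-ol
Product: 13 (1R,2S,4aS)-1-(2-iodoethyl)-1,2,5,5-tetramethyl-1,2,3,4,4a,5,6,7-octahydronaphthalene
Conditions: I2, PPh3, imidazole, CH2Cl2, 0 to 23 °C
Reagents that add atoms: iodine, II
Why: Appel-type iodination of a primary alcohol whose α-carbon is unbranched; no acid is present to move the alkene.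

Step 9
Reactants: 14 2-methylcyclohex-2-en-1-one
Product: 16 (2S,3R)-2,3-dimethyl-2-(prop-2-en-1-yl)cyclohexan-1-one, via aluminium enolate 15 (not isolated)
Conditions: Me3Al, copper thiophene-2-carboxylate Cu(O2CC4H3S) (2 mol %), BINOL-derived phosphoramidite (4 mol %, antipode that sets 3R), Et2O, −30 °C; then MeLi, THF/DMPU, allyl iodide, −30 to 23 °C
Reagents that add atoms: trimethylaluminium, C[Al](C)C; allyl iodide, C=CCI
Why: Copper-catalysed asymmetric conjugate methylation sets C8, and the regiodefined enolate, activated as the aluminate, is allylated anti to the new methyl. This gives the cis-dimethyl C8/C9 pair with the allyl group trans.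

Step 10
Reactants: 16 (2S,3R)-2,3-dimethyl-2-(prop-2-en-1-yl)cyclohexan-1-one
Product: 17 (5R,6S)-5,6-dimethyl-6-(prop-2-en-1-yl)cyclohex-2-en-1-one
Conditions: IBX (2 equiv), DMSO/toluene, 70 °C
Reagents that add atoms: none
Why: IBX dehydrogenation of a ketone that can enolize only toward its CH2 side gives the enone; the terminal alkene is untouched.

Step 11
Reactants: 17 (5R,6S)-5,6-dimethyl-6-(prop-2-en-1-yl)cyclohex-2-en-1-one; 18 2-(3-chloropropyl)-2-methyl-1,3-dioxolane
Product: 20 (5R,6S)-5,6-dimethyl-1-[3-(2-methyl-1,3-dioxolan-2-yl)propyl]-6-(prop-2-en-1-yl)cyclohex-2-en-1-ol, via alkylmagnesium chloride 19 (not isolated)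
Conditions: 18, Mg, THF, reflux; CeCl3, THF, −78 °C; then 17; aq NH4Cl
Reagents that add atoms: none
Why: CeCl3-promoted 1,2-addition of a Grignard reagent to a hindered, non-enolizable enone carbonyl. The carbinol configuration is irrelevant because the next step removes it.

Step 12
Reactants: 20 (5R,6S)-5,6-dimethyl-1-[3-(2-methyl-1,3-dioxolan-2-yl)propyl]-6-(prop-2-en-1-yl)cyclohex-2-en-1-ol
Product: 21 (4S,5R)-4,5-dimethyl-3-[3-(2-methyl-1,3-dioxolan-2-yl)propyl]-4-(prop-2-en-1-yl)cyclohex-2-en-1-one
Conditions: pyridinium chlorochromate [C5H5NH][CrO3Cl] (2 equiv), NaOAc, 4 Å sieves, CH2Cl2, 23 °C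
Reagents that add atoms: pyridinium chlorochromate (carbonyl O), [O-][Cr](=O)(=O)Cl.c1cc[nH+]cc1
Why: Dauben–Babler oxidative transposition: the tertiary allylic chromate ester undergoes a [3,3] shift and is oxidised. The carbonyl ends at C6 and the chain sits on the β-carbon C10; acetate buffering protects the ketal.

Step 13
Reactants: 21 (4S,5R)-4,5-dimethyl-3-[3-(2-methyl-1,3-dioxolan-2-yl)propyl]-4-(prop-2-en-1-yl)cyclohex-2-en-1-one
Product: 22 (3S,4S,5R)-4,5-dimethyl-3-[3-(2-methyl-1,3-dioxolan-2-yl)propyl]-4-(prop-2-en-1-yl)cyclohexan-1-one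
Conditions: Li, NH3(l), THF, t-BuOH (1 equiv), −78 °C; NH4Cl
Reagents that add atoms: none
Why: Dissolving-metal reduction of a β,β-disubstituted enone protonates the β-carbon axially, anti to the axial C9 methyl. The chain ends equatorial and H10 trans to the C9 methyl; the isolated terminal alkene and the ketal are inert.

Step 14
Reactants: 22 (3S,4S,5R)-4,5-dimethyl-3-[3-(2-methyl-1,3-dioxolan-2-yl)propyl]-4-(prop-2-en-1-yl)cyclohexan-1-one
Product: 24 (3R,4S,4aR)-3,4,8-trimethyl-4-(prop-2-en-1-yl)-3,4,4a,5,6,7-hexahydronaphthalen-1(2H)-one, via diketone 23 (not isolated)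
Conditions: 2 M HCl, THF, 23 °C; then KOH, MeOH, 60 °C
Reagents that add atoms: none
Why: Ketal hydrolysis and intramolecular aldol condensation of C5 onto the methyl ketone close ring B; the conjugated enone is the only aldol that can dehydrate. C10 is not epimerizable in 23 or 24.

Step 15
Reactants: 24 (3R,4S,4aR)-3,4,8-trimethyl-4-(prop-2-en-1-yl)-3,4,4a,5,6,7-hexahydronaphthalen-1(2H)-one
Product: 25 (1R,3R,4S,4aR)-3,4,8-trimethyl-4-(prop-2-en-1-yl)-1,2,3,4,4a,5,6,7-octahydronaphthalen-1-ol
Conditions: LiBH(s-Bu)3, THF, −78 °C; then H2O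
Reagents that add atoms: none
Why: As in step 5, equatorial attack by a bulky hydride should give the axial C6 alcohol, cis to H10 and free of 1,3-allylic strain with the C4 methyl.

Step 16
Reactants: 25 (1R,3R,4S,4aR)-3,4,8-trimethyl-4-(prop-2-en-1-yl)-1,2,3,4,4a,5,6,7-octahydronaphthalen-1-ol
Product: 26 (1R,3R,4S,4aR)-3,4,8-trimethyl-4-(prop-2-en-1-yl)-1,2,3,4,4a,5,6,7-octahydronaphthalen-1-yl pyridine-2-carboxylate
Conditions: picolinic acid, DCC, DMAP (cat.), CH2Cl2, 23 °C
Reagents that add atoms: picolinic acid, OC(=O)c1ccccn1
Why: Carbodiimide esterification installs the chelating picolinate leaving group with retention at C6.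

Step 17
Reactants: 13 (1R,2S,4aS)-1-(2-iodoethyl)-1,2,5,5-tetramethyl-1,2,3,4,4a,5,6,7-octahydronaphthalene; 26 (1R,3R,4S,4aR)-3,4,8-trimethyl-4-(prop-2-en-1-yl)-1,2,3,4,4a,5,6,7-octahydronaphthalen-1-yl pyridine-2-carboxylate
Product: 28 allyl bis-octalin hydrocarbon (left C4 and right C9' joined by C11–C12), via alkylmagnesium iodide 27 (not isolated)
Conditions: 13 (2 equiv), Mg, Et2O; CuBr·SMe2 (1 equiv), THF, −40 °C; then 26, −40 to 0 °C
Reagents that add atoms: none
Why: Copper-mediated anti-SN2' substitution of an allylic picolinate by a Grignard reagent, a known way to quaternary carbons. Chelation of magnesium by the picolinate activates the axial C6–O bond, and the alkyl group enters C4 on the opposite (β) face. This puts C11 trans to H10 and the C4 methyl cis, and forms the C5=C6 alkene.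

Step 18
Reactants: 28 allyl bis-octalin hydrocarbon
Product: 29 bis-octalin methyl ketone (C9–CH2–CO–CH3)
Conditions: PdCl2 (10 mol %), CuCl, O2 (1 atm), DMF/THF/H2O, 23 °C
Reagents that add atoms: water (carbonyl O), O
Why: Tsuji–Wacker oxidation; divalent palladium attacks only the monosubstituted alkene with Markovnikov hydroxypalladation, and the two hindered trisubstituted alkenes do not coordinate.

Step 19
Reactants: 29 bis-octalin methyl ketone
Product: 31 bis-octalin propargyl compound (C9–CH2–C≡CH), via enol phosphate 30 (not isolated)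
Conditions: LiN(i-Pr)2 (1.1 equiv), THF, −78 °C; ClP(O)(OEt)2; LiN(i-Pr)2 (2.3 equiv), −78 to 23 °C; H2O
Reagents that add atoms: none
Why: Kinetic deprotonation at the methyl group (the other α-carbon is neopentyl), O-phosphorylation and base-induced elimination of the terminal enol phosphate: the standard methyl ketone to terminal alkyne conversion.

Step 20
Reactants: 32 hexacarbonylchromium
Product: 34 pentacarbonyl[methoxy(vinyl)carbene]chromium, via lithium acylate 33 (not isolated)
Conditions: vinyllithium (from vinyl bromide, t-BuLi 2 equiv, Et2O, −78 °C), 32, Et2O, 0 °C; MeOTf, CH2Cl2, 0 °C; cold filtration, used at once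
Reagents that add atoms: vinyllithium (from vinyl bromide C=CBr), [Li]C=C; methyl trifluoromethanesulfonate, COS(=O)(=O)C(F)(F)F
Why: Fischer carbene synthesis: the organolithium adds to a CO ligand and the acylate is O-methylated. The parent vinyl complex is labile, so it is made immediately before step 21.

Step 21
Reactants: 31 bis-octalin propargyl compound; 34 pentacarbonyl[methoxy(vinyl)carbene]chromium
Product: 35 hydroquinone monomethyl ether with the complete skeleton (2-alkyl-4-methoxyphenol)
Conditions: 34 (2 equiv), THF (0.05 M), 50 °C, Ar; then air, EtOAc, 23 °C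
Reagents that add atoms: none
Why: Dötz benzannulation of an alkenyl(alkoxy)carbene complex of zerovalent chromium with a terminal alkyne, a known reaction class. Loss of one CO lets the alkyne coordinate and insert into the Cr=C bond; CO insertion gives a vinylketene complex. The benzene ring then closes by 6π electrocyclization of the dienylketene, and the cyclohexadienone tautomerizes to the phenol, which air frees from chromium. Three ring C–C bonds form: alkyne CH to carbene carbon, internal alkyne carbon to CO, and CO to the vinyl terminus. No stereocentre is created. The step needs regioselective insertion, and sterics secure it: the neopentyl-type CH2–C9 substituent is placed next to the CO-derived carbon, so the alkyl group ends ortho to OH and para-related OMe comes from the carbene carbon. THF and an alkenyl complex favour phenol over cyclobutenone or furan products. The two hindered trisubstituted alkenes are not cyclopropanated by the alkoxycarbene.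

Step 22
Reactants: 35 hydroquinone monomethyl ether with the complete skeleton
Product: 36 2-alkyl-1,4-benzoquinone with the complete skeleton
Conditions: (NH4)2Ce(NO3)6 (2.5 equiv), MeCN/H2O, 0 °C
Reagents that add atoms: water (carbonyl O), O
Why: Oxidative demethylation of a 4-methoxyphenol by tetravalent cerium; it is fast at 0 °C and isolated trisubstituted alkenes survive, as in prenylated quinone chemistry.

Step 23
Reactants: 36 2-alkyl-1,4-benzoquinone with the complete skeleton
Product: 37 2-alkylhydroquinone with the complete skeleton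
Conditions: Na2S2O4, THF/H2O, 23 °C, N2
Reagents that add atoms: none
Why: Dithionite reduction of a quinone to the hydroquinone; the air-sensitive product is carried on directly.

Step 24
Reactants: 37 2-alkylhydroquinone with the complete skeleton
Product: 38 CNP0243830.4, the bis(hydrogen sulfate)
Conditions: SO3·pyridine (8 equiv), pyridine, 50 °C; then sulfonic acid resin (H+ form), MeOH/H2O, 0 °C
Reagents that add atoms: sulfur trioxide–pyridine complex, [O-]S(=O)(=O)[n+]1ccccc1
Why: O-Sulfation of both phenols with the SO3·pyridine complex under basic conditions, then brief cold cation exchange to the acid form; no skeletal centre is touched.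

## Compound list

1 | 3-acetyl-3-methyloxolan-2-one | CC(=O)C1(C)CCOC1=O | starting material
2 | 5-bromo-3-methylpentan-2-one (racemic) | CC(=O)C(C)CCBr | intermediate
3 | 2-(4-bromobutan-2-yl)-2-methyl-1,3-dioxolane (racemic) | CC(CCBr)C1(C)OCCO1 | intermediate
4 | 4,4-dimethylcyclohex-2-en-1-one | CC1(C)CCC(=O)C=C1 | starting material
5 | [3-(2-methyl-1,3-dioxolan-2-yl)butyl]magnesium bromide | CC(CC[Mg]Br)C1(C)OCCO1 | intermediate
6 | bis[3-(2-methyl-1,3-dioxolan-2-yl)butyl]zinc | CC(CC[Zn]CCC(C)C1(C)OCCO1)C1(C)OCCO1 | intermediate
7 | (3R)-4,4-dimethyl-3-[3-(2-methyl-1,3-dioxolan-2-yl)butyl]cyclohexan-1-one (both side-chain epimers) | O=C1CCC(C)(C)[C@H](CCC(C)C2(C)OCCO2)C1 | intermediate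
8 | (3R)-4,4-dimethyl-3-(3-methyl-4-oxopentyl)cyclohexan-1-one | O=C1CCC(C)(C)[C@H](CCC(C)C(C)=O)C1 | intermediate
9 | (4aS,7S)-4,4,7,8-tetramethyl-3,4,4a,5,6,7-hexahydronaphthalen-1(2H)-one | O=C1CCC(C)(C)[C@@H]2CC[C@H](C)C(C)=C12 | intermediate
10 | (1S,4aS,7S)-4,4,7,8-tetramethyl-1,2,3,4,4a,5,6,7-octahydronaphthalen-1-ol | O[C@H]1CCC(C)(C)[C@@H]2CC[C@H](C)C(C)=C12 | intermediate
11 | ethyl 2-[(1R,2S,4aS)-1,2,5,5-tetramethyl-1,2,3,4,4a,5,6,7-octahydronaphthalen-1-yl]acetate | CCOC(=O)C[C@@]1(C)C2=CCCC(C)(C)[C@@H]2CC[C@@H]1C | intermediate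
12 | 2-[(1R,2S,4aS)-1,2,5,5-tetramethyl-1,2,3,4,4a,5,6,7-octahydronaphthalen-1-yl]ethan-1-ol | OCC[C@@]1(C)C2=CCCC(C)(C)[C@@H]2CC[C@@H]1C | intermediate
13 | (1R,2S,4aS)-1-(2-iodoethyl)-1,2,5,5-tetramethyl-1,2,3,4,4a,5,6,7-octahydronaphthalene | ICC[C@@]1(C)C2=CCCC(C)(C)[C@@H]2CC[C@@H]1C | intermediate
14 | 2-methylcyclohex-2-en-1-one | CC1=CCCCC1=O | starting material
15 | {[(3R)-2,3-dimethylcyclohex-1-en-1-yl]oxy}dimethylalumane | C[C@@H]1CCCC(O[Al](C)C)=C1C | intermediate
16 | (2S,3R)-2,3-dimethyl-2-(prop-2-en-1-yl)cyclohexan-1-one | C[C@@H]1CCCC(=O)[C@@]1(C)CC=C | intermediate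
17 | (5R,6S)-5,6-dimethyl-6-(prop-2-en-1-yl)cyclohex-2-en-1-one | C[C@@H]1CC=CC(=O)[C@@]1(C)CC=C | intermediate
18 | 2-(3-chloropropyl)-2-methyl-1,3-dioxolane | CC1(CCCCl)OCCO1 | starting material
19 | [3-(2-methyl-1,3-dioxolan-2-yl)propyl]magnesium chloride | CC1(CCC[Mg]Cl)OCCO1 | intermediate
20 | (5R,6S)-5,6-dimethyl-1-[3-(2-methyl-1,3-dioxolan-2-yl)propyl]-6-(prop-2-en-1-yl)cyclohex-2-en-1-ol (both C1 epimers) | C[C@@H]1CC=CC(O)(CCCC2(C)OCCO2)[C@@]1(C)CC=C | intermediate
21 | (4S,5R)-4,5-dimethyl-3-[3-(2-methyl-1,3-dioxolan-2-yl)propyl]-4-(prop-2-en-1-yl)cyclohex-2-en-1-one | C[C@@H]1CC(=O)C=C(CCCC2(C)OCCO2)[C@@]1(C)CC=C | intermediate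
22 | (3S,4S,5R)-4,5-dimethyl-3-[3-(2-methyl-1,3-dioxolan-2-yl)propyl]-4-(prop-2-en-1-yl)cyclohexan-1-one | C[C@@H]1CC(=O)C[C@H](CCCC2(C)OCCO2)[C@@]1(C)CC=C | intermediate
23 | (3S,4S,5R)-4,5-dimethyl-3-(4-oxopentyl)-4-(prop-2-en-1-yl)cyclohexan-1-one | C[C@@H]1CC(=O)C[C@H](CCCC(C)=O)[C@@]1(C)CC=C | intermediate
24 | (3R,4S,4aR)-3,4,8-trimethyl-4-(prop-2-en-1-yl)-3,4,4a,5,6,7-hexahydronaphthalen-1(2H)-one | C[C@@H]1CC(=O)C2=C(C)CCC[C@@H]2[C@@]1(C)CC=C | intermediate
25 | (1R,3R,4S,4aR)-3,4,8-trimethyl-4-(prop-2-en-1-yl)-1,2,3,4,4a,5,6,7-octahydronaphthalen-1-ol | C[C@@H]1C[C@@H](O)C2=C(C)CCC[C@@H]2[C@@]1(C)CC=C | intermediate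
26 | (1R,3R,4S,4aR)-3,4,8-trimethyl-4-(prop-2-en-1-yl)-1,2,3,4,4a,5,6,7-octahydronaphthalen-1-yl pyridine-2-carboxylate | C[C@@H]1C[C@@H](OC(=O)c3ccccn3)C2=C(C)CCC[C@@H]2[C@@]1(C)CC=C | intermediate
27 | {2-[(1R,2S,4aS)-1,2,5,5-tetramethyl-1,2,3,4,4a,5,6,7-octahydronaphthalen-1-yl]ethyl}magnesium iodide | I[Mg]CC[C@@]1(C)C2=CCCC(C)(C)[C@@H]2CC[C@@H]1C | intermediate
28 | allyl bis-octalin: left octalin (C4 methyl and tether, C5=C6, C8 methyl, C9 methyl and allyl, C10–H) joined by CH2CH2 to C9' of the right octalin; all centres as in 38 | C[C@@H]1CC=C2[C@H](CCC[C@@]2(C)CC[C@@]2(C)C3=CCCC(C)(C)[C@@H]3CC[C@@H]2C)[C@@]1(C)CC=C | intermediate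
29 | bis-octalin methyl ketone (2-oxopropyl on C9) | C[C@@H]1CC=C2[C@H](CCC[C@@]2(C)CC[C@@]2(C)C3=CCCC(C)(C)[C@@H]3CC[C@@H]2C)[C@@]1(C)CC(C)=O | intermediate
30 | bis-octalin diethyl enol phosphate (2-(diethoxyphosphoryloxy)prop-2-enyl on C9) | C[C@@H]1CC=C2[C@H](CCC[C@@]2(C)CC[C@@]2(C)C3=CCCC(C)(C)[C@@H]3CC[C@@H]2C)[C@@]1(C)CC(=C)OP(=O)(OCC)OCC | intermediate
31 | bis-octalin propargyl compound (prop-2-ynyl on C9) | C[C@@H]1CC=C2[C@H](CCC[C@@]2(C)CC[C@@]2(C)C3=CCCC(C)(C)[C@@H]3CC[C@@H]2C)[C@@]1(C)CC#C | intermediate
32 | hexacarbonylchromium | O=C=[Cr](=C=O)(=C=O)(=C=O)(=C=O)=C=O | starting material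
33 | lithium pentacarbonyl(1-oxidoprop-2-enylidene)chromate | [Li+].[O-]C(C=C)=[Cr](=C=O)(=C=O)(=C=O)(=C=O)=C=O | intermediate
34 | pentacarbonyl[methoxy(vinyl)carbene]chromium | COC(C=C)=[Cr](=C=O)(=C=O)(=C=O)(=C=O)=C=O | intermediate
35 | hydroquinone monomethyl ether: 2-(bis-octalinylmethyl)-4-methoxyphenol | C[C@@H]1CC=C2[C@H](CCC[C@@]2(C)CC[C@@]2(C)C3=CCCC(C)(C)[C@@H]3CC[C@@H]2C)[C@@]1(C)Cc1cc(OC)ccc1O | intermediate
36 | 2-(bis-octalinylmethyl)cyclohexa-2,5-diene-1,4-dione | C[C@@H]1CC=C2[C@H](CCC[C@@]2(C)CC[C@@]2(C)C3=CCCC(C)(C)[C@@H]3CC[C@@H]2C)[C@@]1(C)CC1=CC(=O)C=CC1=O | intermediate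
37 | 2-(bis-octalinylmethyl)benzene-1,4-diol | C[C@@H]1CC=C2[C@H](CCC[C@@]2(C)CC[C@@]2(C)C3=CCCC(C)(C)[C@@H]3CC[C@@H]2C)[C@@]1(C)Cc1cc(O)ccc1O | intermediate
38 | CNP0243830.4, 2-(bis-octalinylmethyl)-1,4-phenylene bis(hydrogen sulfate) | C[C@@H]1CC=C2[C@H](CCC[C@@]2(C)CC[C@@]2(C)C3=CCCC(C)(C)[C@@H]3CC[C@@H]2C)[C@@]1(C)Cc1cc(OS(=O)(=O)O)ccc1OS(=O)(=O)O | target

## Step count and least certain steps

Total: 24 steps. Longest linear sequence: 15 steps (steps 1–8, 17–19, 21–24; the branch through steps 9–16 is equally long).

**Step 21 (key step).** The labile vinylcarbene complex may decompose or self-condense, and carbene-initiated oligomerisation of the terminal alkyne may outrun productive insertion. Fallback: from 31 and 32, use the shelf-stable silylvinyl complex pentacarbonyl{methoxy[(E)-2-(trimethylsilyl)ethenyl]carbene}chromium F1, made from 32 like 34. Its benzannulation with 31 goes through the same vinylketene, but the silyl group migrates from carbon to oxygen in the cyclohexadienone and gives the aryl trimethylsilyl ether F2. Methanolysis (K2CO3, MeOH) of F2 returns to the route at 35.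

**Step 17.** Substitution may occur at the carbinol carbon instead of C4, or stall, because delivery to the β face of C4 passes a boat-like ring B next to C9 while a quaternary centre is formed. Fallback, a sigmatropic union: Grignard reagent 27 (from 13) is carboxylated with CO2 to the propanoic acid F3. Mitsunobu esterification of alcohol 25 with F3 inverts C6 and gives ester F4. Ireland–Claisen rearrangement (LiN(i-Pr)2, Me3SiCl, THF, −78 to 60 °C) delivers the α-carbon suprafacially to the β face of C4 and gives acid F5. Acridinium-photocatalysed hydrodecarboxylation with an excess of a thiol hydrogen donor, to outrun homoallyl radical rearrangement, returns to the route at 28.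

**Step 3.** A γ-branched functionalised dialkylzinc adding next to a gem-dimethyl carbon may react slowly or with eroded enantioselectivity. Fallback, hydride instead of carbon delivered enantioselectively: commercial 4,4-dimethylcyclohexane-1,3-dione and isobutanol (TsOH) give the vinylogous ester 3-isobutoxy-6,6-dimethylcyclohex-2-en-1-one F6. Stork–Danheiser addition of Grignard reagent 5 (from 3) and mild acid give the enone F7. CuH-catalysed asymmetric conjugate reduction (CuCl, NaOt-Bu, p-tol-BINAP antipode for 3R, polymethylhydrosiloxane) returns to the route at 7.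

**Step 6.** At 140 °C with acid, ionisation and dehydration of the hindered axial allylic alcohol to a diene may compete with ketene acetal formation at a fully substituted terminus. Fallback, an enolate Claisen without acid: 10 is acetylated (Ac2O, DMAP) to the acetate F8. Ireland–Claisen rearrangement (LiN(i-Pr)2, Me3SiCl, −78 to 60 °C) gives the acid F9 with the same suprafacial transfer. LiAlH4 reduction of F9 returns to the route at 12.

**Step 19 (with step 18).** Enolisation toward the neopentyl CH2 or incomplete elimination would give allene or internal products, and the palladium of step 18 may move an alkene. Fallback, from 28 by oxidative cleavage and homologation: Lemieux–Johnson oxidation (OsO4 cat., NaIO4, 2,6-lutidine) of the monosubstituted alkene gives the aldehyde F10. Seyferth–Gilbert homologation with the Ohira–Bestmann reagent (K2CO3, MeOH) returns to the route at 31. The risk there is loss of chemoselectivity between the terminal and the two trisubstituted alkenes.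

## Further compounds

F1 | step 21 | pentacarbonyl{methoxy[(E)-2-(trimethylsilyl)ethenyl]carbene}chromium | COC(/C=C/[Si](C)(C)C)=[Cr](=C=O)(=C=O)(=C=O)(=C=O)=C=O
F2 | step 21 | trimethylsilyl ether of 35 | C[C@@H]1CC=C2[C@H](CCC[C@@]2(C)CC[C@@]2(C)C3=CCCC(C)(C)[C@@H]3CC[C@@H]2C)[C@@]1(C)Cc1cc(OC)ccc1O[Si](C)(C)C
F3 | step 17 | 3-[(1R,2S,4aS)-1,2,5,5-tetramethyl-1,2,3,4,4a,5,6,7-octahydronaphthalen-1-yl]propanoic acid | OC(=O)CC[C@@]1(C)C2=CCCC(C)(C)[C@@H]2CC[C@@H]1C
F4 | step 17 | C6-inverted ester of 25 with F3 | C[C@@H]1C[C@H](OC(=O)CC[C@@]3(C)C4=CCCC(C)(C)[C@@H]4CC[C@@H]3C)C2=C(C)CCC[C@@H]2[C@@]1(C)CC=C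
F5 | step 17 | allyl bis-octalin carrying CO2H on C11 | C[C@@H]1CC=C2[C@H](CCC[C@@]2(C)C(C[C@@]2(C)C3=CCCC(C)(C)[C@@H]3CC[C@@H]2C)C(=O)O)[C@@]1(C)CC=C
F6 | step 3 | 3-isobutoxy-6,6-dimethylcyclohex-2-en-1-one | CC(C)COC1=CC(=O)C(C)(C)CC1
F7 | step 3 | 4,4-dimethyl-3-[3-(2-methyl-1,3-dioxolan-2-yl)butyl]cyclohex-2-en-1-one | CC(CCC1=CC(=O)CCC1(C)C)C1(C)OCCO1
F8 | step 6 | (1S,4aS,7S)-4,4,7,8-tetramethyl-1,2,3,4,4a,5,6,7-octahydronaphthalen-1-yl acetate | CC(=O)O[C@H]1CCC(C)(C)[C@@H]2CC[C@H](C)C(C)=C12
F9 | step 6 | 2-[(1R,2S,4aS)-1,2,5,5-tetramethyl-1,2,3,4,4a,5,6,7-octahydronaphthalen-1-yl]acetic acid | OC(=O)C[C@@]1(C)C2=CCCC(C)(C)[C@@H]2CC[C@@H]1C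
F10 | step 19 | bis-octalin aldehyde (2-oxoethyl on C9) | C[C@@H]1CC=C2[C@H](CCC[C@@]2(C)CC[C@@]2(C)C3=CCCC(C)(C)[C@@H]3CC[C@@H]2C)[C@@]1(C)CC=O
A1 | alternative 1 | right octalin acid with one geminal methyl as carboxyl and a silyloxyethyl tether | CC(C)(C)[Si](C)(C)OCC[C@@]1(C)C2=CCC[C@](C)(C(=O)O)[C@@H]2CC[C@@H]1C
A2 | alternative 2 | 1-ethynyl-1-methyl-2-vinylcyclohex-2-ene | C=CC1=CCCC[C@@]1(C)C#C
A3 | alternative 2 | 2-(2,5-dimethoxybenzyl)maleic anhydride | COc1ccc(OC)c(CC2=CC(=O)OC2=O)c1
A4 | alternative 2 | cis-fused Diels–Alder anhydride of the left octalin | O=C1OC(=O)[C@@]2(Cc3cc(OC)ccc3OC)[C@H]3CCC[C@@](C)(C#C)C3=CC[C@@H]12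
A5 | alternative 3 | right octalin with a vinyl group on the quaternary carbon | C=C[C@@]1(C)C2=CCCC(C)(C)[C@@H]2CC[C@@H]1C
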